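The benzo ring of the dihydrobenzofuran is made last. On this ring O1 sits on C7a para to the styryl-bearing C5, the pattern that a 2-oxy-1,3-diene (C7=C7a–C3a=C4) gives with an acceptor alkyne. In one flask, 5-exo-dig addition of a hydroxyl to an alkyne (O1–C7a) closes the dihydrofuran ring as a 2,3-dimethylidene oxolane and a Diels–Alder reaction with methyl propiolate (C4–C5, C6–C7) closes the carbocycle; mild dehydrogenation then gives the arene. The precursor is an acyclic anti (1S,2S)-1,2-diaryl-3-methylidenepent-4-yn-1-ol whose two stereocentres, the later C2 and C3, are set beforehand by a catalytic asymmetric allylboration. The C5 ester is turned into the stilbene, and the methyl ethers are cleaved last.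

Key step: step 6

Remarks on the chemistry
- Atom labels O1, C2, C3, C3a, C4–C7 and C7a are those of the benzofuran system of the target and are used for the corresponding atoms of all intermediates.
- The allylboronate that leads to the anti alcohol has the aryl group trans to CH2B and cis to the alkynyl group. Because alkynyl outranks CH2B under the CIP rules, this isomer is (Z), not (E).
- Assumption: the (S)-phosphoric acid is taken to deliver the (1S) carbinol by analogy with simple allyl- and crotylboronates. The configuration is to be confirmed on the enynol precursor, and the antipodal catalyst is used if the sense proves opposite.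
- The five phenols stay protected as methyl ethers throughout.

Step 1
Reactants: 1 3,5-dimethoxybenzaldehyde; 2 ethyl (triphenyl-λ5-phosphanylidene)acetate
Product: 4 ethyl (2Z)-2-bromo-3-(3,5-dimethoxyphenyl)prop-2-enoate, via bromo ylide 3 (not isolated)
Conditions: NBS (1.0 equiv), CH2Cl2, −20 °C; then 1, −20 °C → rt
Reagents that add atoms: N-bromosuccinimide, O=C1CCC(=O)N1Br
Why: Bromination of the stabilised ylide gives the bromo ylide, whose Wittig reaction with the aryl aldehyde places the ester trans to the aryl group (stabilised-ylide selectivity), so the bromine sits cis to the aryl group where the alkyne is needed.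

Step 2
Reactants: 4 ethyl (2Z)-2-bromo-3-(3,5-dimethoxyphenyl)prop-2-enoate; 5 ethynyltrimethylsilane
Product: 6 ethyl (2E)-3-(3,5-dimethoxyphenyl)-2-[(trimethylsilyl)ethynyl]prop-2-enoate
Conditions: PdCl2(PPh3)2 (3 mol%), CuI (5 mol%), Et3N, THF, rt
Reagents that add atoms: none
Why: Sonogashira coupling of an activated α-bromoacrylate proceeds with retention of the alkene geometry, so the alkynyl group ends up cis to the aryl group.

Step 3
Reactants: 6 ethyl (2E)-3-(3,5-dimethoxyphenyl)-2-[(trimethylsilyl)ethynyl]prop-2-enoate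
Product: 7 (2E)-3-(3,5-dimethoxyphenyl)-2-[(trimethylsilyl)ethynyl]prop-2-en-1-ol
Conditions: i-Bu2AlH (2.2 equiv), CH2Cl2, −78 °C; aq. potassium sodium tartrate work-up
Reagents that add atoms: none
Why: Low-temperature 1,2-reduction of the conjugated ester by the aluminium hydride gives the allylic alcohol and leaves the silyl alkyne and the alkene geometry untouched.

Step 4
Reactants: 7 (2E)-3-(3,5-dimethoxyphenyl)-2-[(trimethylsilyl)ethynyl]prop-2-en-1-ol
Product: 8 2-{(2Z)-3-(3,5-dimethoxyphenyl)-2-[(trimethylsilyl)ethynyl]prop-2-en-1-yl}-4,4,5,5-tetramethyl-1,3,2-dioxaborolane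
Conditions: B2pin2 (1.2 equiv), Pd(MeCN)4(BF4)2 (5 mol%), DMSO/MeOH, 50 °C
Reagents that add atoms: bis(pinacolato)diboron, CC1(C)OB(B2OC(C)(C)C(C)(C)O2)OC1(C)C
Why: Palladium-catalysed borylation of the allylic C–OH bond through an η3-allyl intermediate delivers boron to the unhindered CH2 terminus, and the aryl group keeps the thermodynamically preferred position cis to the slim alkynyl group and trans to CH2B.

Step 5
Reactants: 8 2-{(2Z)-3-(3,5-dimethoxyphenyl)-2-[(trimethylsilyl)ethynyl]prop-2-en-1-yl}-4,4,5,5-tetramethyl-1,3,2-dioxaborolane; 9 4-methoxybenzaldehyde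
Product: 12 (1S,2S)-2-(3,5-dimethoxyphenyl)-1-(4-methoxyphenyl)-3-methylidenepent-4-yn-1-ol, via O-boryl adduct 10 (not isolated), via silylated alkynol 11 (not isolated)
Conditions: (S)-3,3'-bis(2,4,6-triisopropylphenyl)-1,1'-binaphthyl-2,2'-diyl hydrogen phosphate (10 mol%), 4 Å MS, toluene, 0 °C → rt; then K2CO3 (0.5 equiv), MeOH, rt
Reagents that add atoms: none
Why: Chiral-phosphoric-acid-catalysed allylboration runs through a closed chair transition state with both aryl groups equatorial, so the boronate geometry fixes the anti relation (C2), while the acid, hydrogen-bonded to a boronate oxygen and the formyl C–H, selects the Si face of the aldehyde (C1 = S), and methanolysis then cleaves the O–B and C–Si bonds.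

Step 6
Reactants: 12 (1S,2S)-2-(3,5-dimethoxyphenyl)-1-(4-methoxyphenyl)-3-methylidenepent-4-yn-1-ol; 13 methyl propiolate
Product: 15 methyl (2S,3S)-3-(3,5-dimethoxyphenyl)-2-(4-methoxyphenyl)-2,3,4,7-tetrahydro-1-benzofuran-5-carboxylate, via dimethylidene oxolane 14 (not isolated)
Conditions: (Ph3P)AuNTf2 (2 mol%), 2,6-di-tert-butylpyridine (10 mol%), 13 (5 equiv), 4 Å MS, toluene, rt → 60 °C
Reagents that add atoms: none
Why: Proposed new method: the cationic gold centre π-activates the terminal alkyne of 12 and the C1 hydroxyl adds in Markovnikov fashion to the internal alkyne carbon (O1–C7a), protodeauration then releasing the s-cis-locked 2-oxy-1,3-diene 14 (C7=C7a–C3a=C4), which adds 13 in a concerted, normal-electron-demand [4+2] cycloaddition (C6–C7 and C4–C5) to give the 1,4-cyclohexadiene 15. The closest known reaction types are the gold- or palladium-catalysed cycloisomerisation of pent-4-yn-1-ols to 2-methylideneoxolanes and the Diels–Alder reaction of 2-alkoxy-1,3-dienes with propiolates, each established separately but not yet merged on a 3-methylidene alkynol with the diene intercepted as it forms. The oxolane ring closes by 5-exo-dig attack of oxygen on the activated alkyne, and the six-membered carbocycle closes by the intermolecular [4+2] cycloaddition across the two exocyclic methylidene termini. No stereocentre is created: C2 and C3 are carried over unchanged from 12, and the hindered pyridine buffer removes adventitious acid that could shift the exocyclic double bonds towards a furan through the doubly allylic C3–H. The step needs oxygen rather than the dimethoxyphenyl ring to attack the alkyne, which the nearer hydroxyl nucleophile secures, and it needs para regiochemistry, which the ring oxygen secures by placing the largest HOMO coefficient on C7 so that C7 joins the unsubstituted β-carbon of 13 and the ester lands on C5.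

Step 7
Reactants: 15 methyl (2S,3S)-3-(3,5-dimethoxyphenyl)-2-(4-methoxyphenyl)-2,3,4,7-tetrahydro-1-benzofuran-5-carboxylate
Product: 16 methyl (2S,3S)-3-(3,5-dimethoxyphenyl)-2-(4-methoxyphenyl)-2,3-dihydro-1-benzofuran-5-carboxylate
Conditions: DDQ (1.05 equiv), CH2Cl2, 0 °C
Reagents that add atoms: none
Why: DDQ dehydrogenation of a 1,4-cyclohexadiene (hydride abstraction from the doubly allylic C4 or C7, then proton loss) is driven by aromatisation and is fast at 0 °C, far below what is needed to dehydrogenate the dihydrofuran ring, so C2 and C3 are kept.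

Step 8
Reactants: 16 methyl (2S,3S)-3-(3,5-dimethoxyphenyl)-2-(4-methoxyphenyl)-2,3-dihydro-1-benzofuran-5-carboxylate
Product: 17 [(2S,3S)-3-(3,5-dimethoxyphenyl)-2-(4-methoxyphenyl)-2,3-dihydro-1-benzofuran-5-yl]methanol
Conditions: i-Bu2AlH (2.5 equiv), CH2Cl2, −78 → 0 °C; aq. potassium sodium tartrate work-up
Reagents that add atoms: none
Why: Hydride reduction of the aryl ester to the benzylic alcohol meets no other reducible group in the molecule.

Step 9
Reactants: 17 [(2S,3S)-3-(3,5-dimethoxyphenyl)-2-(4-methoxyphenyl)-2,3-dihydro-1-benzofuran-5-yl]methanol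
Product: 18 (2S,3S)-3-(3,5-dimethoxyphenyl)-2-(4-methoxyphenyl)-2,3-dihydro-1-benzofuran-5-carbaldehyde
Conditions: MnO2 (activated, excess), CH2Cl2, rt
Reagents that add atoms: none
Why: Heterogeneous MnO2 oxidation is selective for benzylic alcohols, stops at the aldehyde and is neutral, so the benzylic stereocentres are not endangered.

Step 10
Reactants: 18 (2S,3S)-3-(3,5-dimethoxyphenyl)-2-(4-methoxyphenyl)-2,3-dihydro-1-benzofuran-5-carbaldehyde; 19 diethyl [(3,5-dimethoxyphenyl)methyl]phosphonate
Product: 20 (2S,3S)-3-(3,5-dimethoxyphenyl)-5-[(E)-2-(3,5-dimethoxyphenyl)ethenyl]-2-(4-methoxyphenyl)-2,3-dihydro-1-benzofuran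
Conditions: 19, KOtBu, THF, 0 °C; then 18, 0 °C → rt
Reagents that add atoms: none
Why: Horner–Wadsworth–Emmons olefination of an aryl aldehyde with a benzylic phosphonate anion gives the (E)-stilbene through the favoured anti elimination pathway, and C3–H is not acidic enough to be touched by the alkoxide at this temperature.

Step 11
Reactants: 20 (2S,3S)-3-(3,5-dimethoxyphenyl)-5-[(E)-2-(3,5-dimethoxyphenyl)ethenyl]-2-(4-methoxyphenyl)-2,3-dihydro-1-benzofuran
Product: 21 (2S,3S)-trans-δ-viniferin
Conditions: BBr3 (12 equiv), CH2Cl2, −78 °C → rt; then MeOH, aq. NaHCO3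
Reagents that add atoms: none
Why: Lewis-acid ether cleavage (bromide attack on the methyl group of each O→B adduct) frees the five phenols, C3 has no pathway to change, and any reversible ionisation of the benzylic O1–C2 bond recloses to the trans ring.

Compound list
1 | 3,5-dimethoxybenzaldehyde | COc1cc(C=O)cc(OC)c1 | starting material
2 | ethyl (triphenyl-λ5-phosphanylidene)acetate | CCOC(=O)C=P(c1ccccc1)(c1ccccc1)c1ccccc1 | starting material
3 | ethyl bromo(triphenyl-λ5-phosphanylidene)acetate | CCOC(=O)C(Br)=P(c1ccccc1)(c1ccccc1)c1ccccc1 | intermediate (not isolated)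
4 | ethyl (2Z)-2-bromo-3-(3,5-dimethoxyphenyl)prop-2-enoate | CCOC(=O)/C(Br)=C/c1cc(OC)cc(OC)c1 | intermediate
5 | ethynyltrimethylsilane | C#C[Si](C)(C)C | starting material
6 | ethyl (2E)-3-(3,5-dimethoxyphenyl)-2-[(trimethylsilyl)ethynyl]prop-2-enoate | CCOC(=O)/C(C#C[Si](C)(C)C)=C/c1cc(OC)cc(OC)c1 | intermediate
7 | (2E)-3-(3,5-dimethoxyphenyl)-2-[(trimethylsilyl)ethynyl]prop-2-en-1-ol | OC/C(C#C[Si](C)(C)C)=C/c1cc(OC)cc(OC)c1 | intermediate
8 | 2-{(2Z)-3-(3,5-dimethoxyphenyl)-2-[(trimethylsilyl)ethynyl]prop-2-en-1-yl}-4,4,5,5-tetramethyl-1,3,2-dioxaborolane | CC1(C)OB(C/C(C#C[Si](C)(C)C)=C/c2cc(OC)cc(OC)c2)OC1(C)C | intermediate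
9 | 4-methoxybenzaldehyde | COc1ccc(C=O)cc1 | starting material
10 | 2-{[(1S,2S)-2-(3,5-dimethoxyphenyl)-1-(4-methoxyphenyl)-3-methylidene-5-(trimethylsilyl)pent-4-yn-1-yl]oxy}-4,4,5,5-tetramethyl-1,3,2-dioxaborolane | COc1ccc([C@@H](OB2OC(C)(C)C(C)(C)O2)[C@H](C(=C)C#C[Si](C)(C)C)c2cc(OC)cc(OC)c2)cc1 | intermediate (not isolated)
11 | (1S,2S)-2-(3,5-dimethoxyphenyl)-1-(4-methoxyphenyl)-3-methylidene-5-(trimethylsilyl)pent-4-yn-1-ol | COc1ccc([C@@H](O)[C@H](C(=C)C#C[Si](C)(C)C)c2cc(OC)cc(OC)c2)cc1 | intermediate (not isolated)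
12 | (1S,2S)-2-(3,5-dimethoxyphenyl)-1-(4-methoxyphenyl)-3-methylidenepent-4-yn-1-ol | COc1ccc([C@@H](O)[C@H](C(=C)C#C)c2cc(OC)cc(OC)c2)cc1 | intermediate
13 | methyl propiolate | C#CC(=O)OC | starting material
14 | (2S,3S)-3-(3,5-dimethoxyphenyl)-2-(4-methoxyphenyl)-4,5-dimethylideneoxolane | COc1ccc([C@H]2OC(=C)C(=C)[C@@H]2c2cc(OC)cc(OC)c2)cc1 | intermediate (not isolated)
15 | methyl (2S,3S)-3-(3,5-dimethoxyphenyl)-2-(4-methoxyphenyl)-2,3,4,7-tetrahydro-1-benzofuran-5-carboxylate | COc1ccc([C@H]2OC3=C(CC(C(=O)OC)=CC3)[C@@H]2c2cc(OC)cc(OC)c2)cc1 | intermediate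
16 | methyl (2S,3S)-3-(3,5-dimethoxyphenyl)-2-(4-methoxyphenyl)-2,3-dihydro-1-benzofuran-5-carboxylate | COc1ccc([C@H]2Oc3ccc(C(=O)OC)cc3[C@@H]2c2cc(OC)cc(OC)c2)cc1 | intermediate
17 | [(2S,3S)-3-(3,5-dimethoxyphenyl)-2-(4-methoxyphenyl)-2,3-dihydro-1-benzofuran-5-yl]methanol | COc1ccc([C@H]2Oc3ccc(CO)cc3[C@@H]2c2cc(OC)cc(OC)c2)cc1 | intermediate
18 | (2S,3S)-3-(3,5-dimethoxyphenyl)-2-(4-methoxyphenyl)-2,3-dihydro-1-benzofuran-5-carbaldehyde | COc1ccc([C@H]2Oc3ccc(C=O)cc3[C@@H]2c2cc(OC)cc(OC)c2)cc1 | intermediate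
19 | diethyl [(3,5-dimethoxyphenyl)methyl]phosphonate | CCOP(=O)(Cc1cc(OC)cc(OC)c1)OCC | starting material
20 | (2S,3S)-3-(3,5-dimethoxyphenyl)-5-[(E)-2-(3,5-dimethoxyphenyl)ethenyl]-2-(4-methoxyphenyl)-2,3-dihydro-1-benzofuran | COc1ccc([C@H]2Oc3ccc(/C=C/c4cc(OC)cc(OC)c4)cc3[C@@H]2c2cc(OC)cc(OC)c2)cc1 | intermediate
21 | (2S,3S)-trans-δ-viniferin, 5-[(2S,3S)-5-[(E)-2-(3,5-dihydroxyphenyl)ethenyl]-2-(4-hydroxyphenyl)-2,3-dihydro-1-benzofuran-3-yl]benzene-1,3-diol | Oc1ccc([C@H]2Oc3ccc(/C=C/c4cc(O)cc(O)c4)cc3[C@@H]2c2cc(O)cc(O)c2)cc1 | target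

Total step count: 11
Longest linear sequence: 11 steps (1 to 21; compounds 2, 5, 9, 13 and 19 are bought)

Steps most likely to fail

1. Step 6. The exocyclic diene may drift to an endocyclic or furan isomer, or oligomerise, before it is intercepted. The dimethoxyphenyl ring may attack the activated alkyne in place of oxygen. The cycloaddition may not be fully para-selective. The fallback uses known reaction types only, sets out from 12 and comes back at 16. Compound 12 is cyclised by anti iodo-etherification (I2, NaHCO3, MeCN, 0 °C; 5-exo-dig) to (2S,3S)-3-(3,5-dimethoxyphenyl)-5-[(E)-iodomethylidene]-2-(4-methoxyphenyl)-4-methylideneoxolane F1. Heck coupling of this vinyl iodide with methyl acrylate (Pd(OAc)2, PPh3, Et3N, DMF, 60 °C) should give the triene ester methyl (2E,4E)-4-[(4S,5S)-4-(3,5-dimethoxyphenyl)-5-(4-methoxyphenyl)-3-methylideneoxolan-2-ylidene]but-2-enoate F2, in which the new vinyl group is cis to C3a. Heating (toluene, 100 °C) should bring about disrotatory 6π-electrocyclisation (C4–C5) to methyl (2S,3S)-3-(3,5-dimethoxyphenyl)-2-(4-methoxyphenyl)-2,3,4,5-tetrahydro-1-benzofuran-5-carboxylate F3 (C5 epimers). Here the ester position is fixed by connectivity, not by orbital coefficients. DDQ (CH2Cl2, 0 °C → rt) then dehydrogenates this cyclohexadiene to 16.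

2. Step 5. The phosphoric acid may discriminate poorly between the aldehyde faces with a hindered, doubly substituted boronate, or the catalysed pathway may be slow enough for unselective background addition to compete. The fallback replaces catalyst control by classical resolution, sets out from 8 (with 9) and comes back at 12. The two are combined under achiral acid catalysis (diphenyl phosphate, toluene, rt), which keeps the chair-controlled anti selectivity. This gives 10 together with its enantiomer 2-{[(1R,2R)-2-(3,5-dimethoxyphenyl)-1-(4-methoxyphenyl)-3-methylidene-5-(trimethylsilyl)pent-4-yn-1-yl]oxy}-4,4,5,5-tetramethyl-1,3,2-dioxaborolane F4. Aqueous work-up gives 11 together with (1R,2R)-2-(3,5-dimethoxyphenyl)-1-(4-methoxyphenyl)-3-methylidene-5-(trimethylsilyl)pent-4-yn-1-ol F5. Esterification with (S)-2-methoxy-2-phenylacetic acid (DCC, DMAP, CH2Cl2, 0 °C) gives two diastereomers, separated by chromatography or crystallisation: (1S,2S)-2-(3,5-dimethoxyphenyl)-1-(4-methoxyphenyl)-3-methylidene-5-(trimethylsilyl)pent-4-yn-1-yl (2S)-2-methoxy-2-phenylacetate F6 and its (1R,2R)-configured diastereomer (2S)-2-methoxy-2-phenylacetate F7. K2CO3 in MeOH then cleaves the ester and the C–Si bond of the (1S,2S) ester in one operation and delivers 12.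

3. Step 11. The boron halide may open the benzylic O1–C2 bond by ionisation at C2, and acid may oligomerise the electron-rich stilbene, while the resorcinol methyl ethers are still being cleaved. The fallback separates ether cleavage from ring integrity, sets out from 20 and comes back at 21. The cleavage is driven to completion regardless of ring opening. The crude product then contains the ring-opened hexaphenol 5-[(E)-2-{3-[(1S)-1-(3,5-dihydroxyphenyl)-2-hydroxy-2-(4-hydroxyphenyl)ethyl]-4-hydroxyphenyl}ethenyl]benzene-1,3-diol F8 (carbinol epimers, C3 configuration retained). This is recyclised with catalytic TsOH in MeCN at rt through the para-quinone methide: 5-exo-trig attack of the ortho phenol anti to the C3 aryl group should re-form the trans ring of 21 from either carbinol epimer.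

Further compounds
F1 | step 6 | (2S,3S)-3-(3,5-dimethoxyphenyl)-5-[(E)-iodomethylidene]-2-(4-methoxyphenyl)-4-methylideneoxolane | COc1ccc([C@H]2O/C(=C/I)C(=C)[C@@H]2c2cc(OC)cc(OC)c2)cc1
F2 | step 6 | methyl (2E,4E)-4-[(4S,5S)-4-(3,5-dimethoxyphenyl)-5-(4-methoxyphenyl)-3-methylideneoxolan-2-ylidene]but-2-enoate | COc1ccc([C@H]2O/C(=C/C=C/C(=O)OC)C(=C)[C@@H]2c2cc(OC)cc(OC)c2)cc1
F3 | step 6 | methyl (2S,3S)-3-(3,5-dimethoxyphenyl)-2-(4-methoxyphenyl)-2,3,4,5-tetrahydro-1-benzofuran-5-carboxylate (C5 epimers) | COc1ccc([C@H]2OC3=C(CC(C(=O)OC)C=C3)[C@@H]2c2cc(OC)cc(OC)c2)cc1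
F4 | step 5 | 2-{[(1R,2R)-2-(3,5-dimethoxyphenyl)-1-(4-methoxyphenyl)-3-methylidene-5-(trimethylsilyl)pent-4-yn-1-yl]oxy}-4,4,5,5-tetramethyl-1,3,2-dioxaborolane | COc1ccc([C@H](OB2OC(C)(C)C(C)(C)O2)[C@@H](C(=C)C#C[Si](C)(C)C)c2cc(OC)cc(OC)c2)cc1
F5 | step 5 | (1R,2R)-2-(3,5-dimethoxyphenyl)-1-(4-methoxyphenyl)-3-methylidene-5-(trimethylsilyl)pent-4-yn-1-ol | COc1ccc([C@H](O)[C@@H](C(=C)C#C[Si](C)(C)C)c2cc(OC)cc(OC)c2)cc1
F6 | step 5 | (1S,2S)-2-(3,5-dimethoxyphenyl)-1-(4-methoxyphenyl)-3-methylidene-5-(trimethylsilyl)pent-4-yn-1-yl (2S)-2-methoxy-2-phenylacetate | COc1ccc([C@@H](OC(=O)[C@@H](OC)c2ccccc2)[C@H](C(=C)C#C[Si](C)(C)C)c2cc(OC)cc(OC)c2)cc1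
F7 | step 5 | (1R,2R)-2-(3,5-dimethoxyphenyl)-1-(4-methoxyphenyl)-3-methylidene-5-(trimethylsilyl)pent-4-yn-1-yl (2S)-2-methoxy-2-phenylacetate | COc1ccc([C@H](OC(=O)[C@@H](OC)c2ccccc2)[C@@H](C(=C)C#C[Si](C)(C)C)c2cc(OC)cc(OC)c2)cc1
F8 | step 11 | 5-[(E)-2-{3-[(1S)-1-(3,5-dihydroxyphenyl)-2-hydroxy-2-(4-hydroxyphenyl)ethyl]-4-hydroxyphenyl}ethenyl]benzene-1,3-diol (carbinol epimers) | OC(c1ccc(O)cc1)[C@@H](c1cc(O)cc(O)c1)c1cc(/C=C/c2cc(O)cc(O)c2)ccc1O
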